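All constants come from no measurement; the run is a simulation.

substrate 0.050 M; salt in the second phase 0.0500 M; spent carrier 10 mM; time 4.0 min; volume of the second phase over the first 1.0

- how much product and crystals together there is at 4.0 min, in percent of the substrate charged
- the change that raises the amount of product and crystals together at 4.0 min, in percent of the substrate charged most ("none" if none brings more than 2 percentage points) (west / north / south / none)
- amount of product and crystals together at 4.0 min, in percent of the substrate charged, after north

- west: doubling the solubility in step 4, all else as stated
- north: doubling the dissolution coefficient of step 4, all else as stated
- south: doubling the amount of salt in the second phase, all else as stated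

- amounts and yields of product count crystals too
- in the second phase: salt in the second phase, spent salt in the second phase; everything else is in the first
- charges count per volume of the first phase; a concentration in a rate is the amount of a species over the volume of its own phase; every rate counts per litre of the first phase
- given per volume of solution although it is solid: crystals
- run time (flask): 4.0 min

    spent carrier + salt in the second phase ⇌ fresh carrier + spent salt in the second phase (K1 = 3.48, k1 = 14.3 L mol⁻¹ s⁻¹)
    substrate + fresh carrier → product + spent carrier (k2 = 0.509 L mol⁻¹ s⁻¹)
    fresh carrier ⇌ dormant form (K3 = 1.75, k3 = 0.00306 s⁻¹)
    crystals ⇌ product, rate k4*(cs4 - [product]) while solid is left; crystals form when [product] > cs4 (cs4 = 25 mM, k4 = 0.188 s⁻¹)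

Start with the balance of the carrier, the reagent charged in the smaller amount: its charge is 0.200 of the substrate charge. Its fractions, spent, fresh and dormant, add up to one. Salt in the second phase makes spent carrier fresh, fresh carrier turns substrate into product and becomes spent, and fresh carrier also drifts into the dormant form.

1. Multiply the rate constant of substrate with fresh carrier, 0.509 L mol⁻¹ s⁻¹, by the carrier charge and the time: 1.22. This is the carrier dose. If f is the fresh fraction averaged over the run, the fraction of substrate left is exp(−f × dose), a pseudo-first-order rule.

2. The bench habit is f = 1, which converts 70.5%.

3. That stops working here: the run lasts 1.66 relaxation half-lives of fresh carrier and dormant form. The pair has gone 0.685 of the way to equilibrium, so dormant over fresh is about 0.772 at the end.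

4. Salt exchange is quick, 0.715 s⁻¹ against 0.0255 s⁻¹ for fresh carrier on substrate, so I hold it at equilibrium. Suppose 0.5 of the substrate has reacted and the whole carrier charge has taken salt: salt left is 0.300 of its charge, and spent over fresh is 0.670.

5. The balance gives a final f of 0.409. A straight line from 1 averages 0.705, so I commit to 57.7%. Doubled salt leaves 0.650 of its charge and gives 60.5%, a gain of 2.8 percentage points against the margin of 2 points. Crystals enter neither f nor the dose, so west and north change nothing.

The forecast gives 52% for y, south as the best change and 52% after north; its y is lower than mine and rests on “slow substrate turnover as salt depletes and some carrier goes dormant”.

The simulation gives 51.5%. South adds 4.8 points, west 0 points and north 0 points, so south is best and north stays at 51.5%.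

In this flask, spent carrier has a forward half-life of 2.9 s at 4.00 min, against 2.40 min for the relaxation with the dormant form. At that time the carrier charge stands at 40.4% fresh, 25.0% spent and 34.6% dormant. Read back through the dose, this flask has f = 0.593. The neighbour charged with 0.0025 M of spent carrier has a dose of 0.305, so that f gives 16.6%, and that neighbour flask reads 19.1%.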